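Numbering: ring A is the dimethoxybenzo ring. Ring B is the cyclohexanone ring, with C1 the carbonyl, C2 and C3 the methyl-bearing carbons and C4 the aryl-bearing carbon. Ring C is the pendant aryl.
Cuts, in retrosynthetic order: the phenol goes back to its benzyl ether. C4–H and C4–ring C go back to a C4 ketone, with C1 masked as a dimethyl ketal. C3–CH3 and C2–CH3 go back to a C2=C3 enone.
Enabling feature: the trans methyls sit on adjacent C2 and C3, between two benzylic carbons. Ring A carries its methoxy groups symmetrically on C6 and C7, so C1 and C4 are equivalent, and one achiral naphthoquinone monoketal with a single enone serves.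
Forward: rings A and B come ready-made from 6,7-dimethoxy-1-tetralone by aromatisation and oxidative ketalisation, and no ring is built. The two methyls are added across C2=C3, ring C is joined at C4, the C4 oxygen is removed and the phenol is freed.
Stereochemistry: C2 comes from the chiral copper–phosphoramidite catalyst, C3 from anti alkylation of the enolate, and C4 from hydride delivery anti to the C3 methyl. Once the ketone is freed, C2 already holds its more stable equatorial position.

Key step: step 4

Assumption: L is (R)-1,1'-binaphthalene-2,2'-diyl N,N-bis[(S)-1-phenylethyl]phosphoramidite. This antipode is taken to deliver methyl to the enone face that gives the (S) β-centre, by analogy with its sense on cyclohex-2-enone. Both antipodes are commercial, so the other is used if the sense is reversed on the benzo-fused monoketal.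

Step 1
Reactants: 1 6,7-dimethoxy-3,4-dihydronaphthalen-1(2H)-one (6,7-dimethoxy-1-tetralone)
Product: 2 2-bromo-6,7-dimethoxy-3,4-dihydronaphthalen-1(2H)-one (racemic)
Conditions: CuBr2 (2.1 equiv), EtOAc/CHCl3, reflux
Reagents that add atoms: copper dibromide, Br[Cu]Br
Why: Heterogeneous α-bromination of an aryl ketone with CuBr2 acts on the enol at C2 and, unlike Br2, should spare the electron-rich ring A; the new centre is racemic and is erased in step 2.

Step 2
Reactants: 2 2-bromo-6,7-dimethoxy-3,4-dihydronaphthalen-1(2H)-one
Product: 3 6,7-dimethoxynaphthalen-1-ol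
Conditions: LiBr, Li2CO3, DMF, 130 °C, Ar
Reagents that add atoms: none
Why: Base-mediated E2 dehydrobromination across C2–C3 followed by enolisation is driven by aromatisation of ring B to the 1-naphthol, and the carbonate base is too mild to touch the aryl methyl ethers.

Step 3
Reactants: 3 6,7-dimethoxynaphthalen-1-ol
Product: 5 4,4,6,7-tetramethoxynaphthalen-1(4H)-one, via trimethoxynaphthol 4 (not isolated)
Conditions: PhI(OAc)2 (2.2 equiv), MeOH, 0 °C → rt; aq. NaHCO3
Reagents that add atoms: methanol, CO
Why: Oxidative dearomatisation of a phenol by a trivalent iodine reagent in methanol: the first equivalent puts a methoxy group on the free para carbon to give 4 after rearomatisation, and the second oxidises this 4-methoxynaphthol to the para-quinone monoketal, para attack being the normal course for 1-naphthols with a free C4.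

Step 4
Reactants: 5 4,4,6,7-tetramethoxynaphthalen-1(4H)-one; 6 trimethylaluminium; 7 iodomethane
Product: 10 (2S,3S)-4,4,6,7-tetramethoxy-2,3-dimethyl-3,4-dihydronaphthalen-1(2H)-one, via dimethylaluminium enolate 8 (not isolated), via lithium aluminate enolate 9 (not isolated)
Conditions: Cu(O2CC4H3S) (copper thiophene-2-carboxylate, 5 mol %), L (10 mol %), Me3Al (1.4 equiv), Et2O, −30 °C; then MeLi (1.4 equiv), −30 °C; then DMPU, MeI (5 equiv), → 0 °C; aq. potassium sodium tartrate/NaHCO3
Reagents that add atoms: trimethylaluminium, C[Al](C)C; iodomethane, CI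
Why: The ligated methylcopper species made from Me3Al binds the enone π bond of 5, adds at the β-carbon to give a trivalent copper alkyl and collapses by reductive elimination, forming the C–CH3 bond next to the ketal (target C2) and leaving aluminium enolate 8; MeLi then converts 8 into the nucleophilic aluminate 9, which displaces iodide from MeI in an SN2 step to form the second C–CH3 bond (target C3). The closest known reaction type is the copper–phosphoramidite-catalysed asymmetric conjugate addition of organozinc and organoaluminium reagents to cyclic enones and benzoquinone monoketals, joined to the ate-activated alkylation of aluminium enolates. No ring is closed, and rings A and B pass through unchanged. The β-centre is set by the chiral ligand, which distinguishes the enantiotopic faces of the flat, achiral enone; the α-centre is set by the substrate, because the half-chair enolate holds the new β-methyl pseudoaxial beside the two ketal methoxy groups, so MeI approaches the opposite face, and the trans isomer is also the more stable one at this enolisable carbon. The step needs 1,4- over 1,2-addition (secured by copper catalysis at low temperature in Et2O), a single reaction site (5 has one enone and its carbonyl has one enolisable α-carbon) and survival of the ketal (aluminate formation switches off the Lewis acidity before warming, and the work-up is kept basic).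

Step 5
Reactants: 11 5-bromo-2-methoxyphenol
Product: 12 2-(benzyloxy)-4-bromo-1-methoxybenzene
Conditions: BnBr, K2CO3, DMF, rt
Reagents that add atoms: benzyl bromide, BrCc1ccccc1
Why: Williamson etherification of the phenoxide with a reactive benzylic halide; the benzyl ether tolerates n-BuLi at −78 °C, the organocerium reagent and cold TFA, and leaves by hydrogenolysis at the end.

Step 6
Reactants: 12 2-(benzyloxy)-4-bromo-1-methoxybenzene; 10 (2S,3S)-4,4,6,7-tetramethoxy-2,3-dimethyl-3,4-dihydronaphthalen-1(2H)-one
Product: 16 (2S,3S,4R)-4-[3-(benzyloxy)-4-methoxyphenyl]-4-hydroxy-6,7-dimethoxy-2,3-dimethyl-3,4-dihydronaphthalen-1(2H)-one, via aryllithium 13 (not isolated), via arylcerium dichloride 14 (not isolated), via ketal carbinol 15 (not isolated)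
Conditions: 12, n-BuLi, THF, −78 °C; anhydrous CeCl3, THF, −78 °C; then 10, −78 → −40 °C; then 0.5 M aq. HCl, THF, 0 °C, brief
Reagents that add atoms: water, O
Why: Bromine–lithium exchange and transmetalation give a weakly basic organocerium reagent that undergoes 1,2-addition to the enolisable ketone instead of deprotonating it, the aryl group arriving anti to the adjacent methyl (a centre that step 7 erases), and acid hydrolysis of the aryl dimethyl ketal through its oxocarbenium ion should be far faster in a water-rich medium than ionisation of the carbinol, which the freed ortho carbonyl then deactivates further.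

Step 7
Reactants: 16 (2S,3S,4R)-4-[3-(benzyloxy)-4-methoxyphenyl]-4-hydroxy-6,7-dimethoxy-2,3-dimethyl-3,4-dihydronaphthalen-1(2H)-one
Product: 17 (2S,3R,4R)-4-[3-(benzyloxy)-4-methoxyphenyl]-6,7-dimethoxy-2,3-dimethyl-3,4-dihydronaphthalen-1(2H)-one
Conditions: Et3SiH (10 equiv), CH2Cl2, −40 °C; TFA (5 equiv) added last, → 0 °C; aq. NaHCO3
Reagents that add atoms: none
Why: Kursanov–Parnes ionic hydrogenation: TFA ionises the doubly benzylic tertiary alcohol to a cation stabilised by the para-methoxy groups of rings A and C, allylic strain against ring C holds the C3 methyl pseudoaxial, and Et3SiH, present in large excess before the acid arrives, delivers hydride to the opposite face, setting C4 as (R) with the aryl group cis to the C3 methyl, while the aryl ketone is not reduced at this temperature.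

Step 8
Reactants: 17 (2S,3R,4R)-4-[3-(benzyloxy)-4-methoxyphenyl]-6,7-dimethoxy-2,3-dimethyl-3,4-dihydronaphthalen-1(2H)-one
Product: 18 (2S,3R,4R)-4-(3-hydroxy-4-methoxyphenyl)-6,7-dimethoxy-2,3-dimethyl-3,4-dihydronaphthalen-1(2H)-one
Conditions: H2 (1 atm), Pd/C, EtOAc/EtOH, rt
Reagents that add atoms: none
Why: Catalytic hydrogenolysis of the benzyl aryl ether under neutral conditions at one atmosphere should leave the electron-rich aryl ketone, the C4–H bond and the three stereocentres untouched.

Compound list
1 | 6,7-dimethoxy-3,4-dihydronaphthalen-1(2H)-one | COc1cc2c(cc1OC)C(=O)CCC2 | starting material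
2 | 2-bromo-6,7-dimethoxy-3,4-dihydronaphthalen-1(2H)-one (racemic) | COc1cc2c(cc1OC)C(=O)C(Br)CC2 | intermediate
3 | 6,7-dimethoxynaphthalen-1-ol | COc1cc2cccc(O)c2cc1OC | intermediate
4 | 4,6,7-trimethoxynaphthalen-1-ol (not isolated) | COc1cc2c(O)ccc(OC)c2cc1OC | intermediate
5 | 4,4,6,7-tetramethoxynaphthalen-1(4H)-one | COc1cc2c(cc1OC)C(OC)(OC)C=CC2=O | intermediate
6 | trimethylaluminium | C[Al](C)C | starting material
7 | iodomethane | CI | starting material
8 | dimethylaluminium (S)-4,4,6,7-tetramethoxy-3-methyl-3,4-dihydronaphthalen-1-olate (not isolated) | COc1cc2c(cc1OC)C(OC)(OC)[C@@H](C)C=C2O[Al](C)C | intermediate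
9 | lithium trimethyl[(S)-4,4,6,7-tetramethoxy-3-methyl-3,4-dihydronaphthalen-1-olato]aluminate (not isolated) | [Li+].COc1cc2c(cc1OC)C(OC)(OC)[C@@H](C)C=C2O[Al-](C)(C)C | intermediate
10 | (2S,3S)-4,4,6,7-tetramethoxy-2,3-dimethyl-3,4-dihydronaphthalen-1(2H)-one (trans) | O=C1c2cc(OC)c(OC)cc2C(OC)(OC)[C@@H](C)[C@@H]1C | intermediate
11 | 5-bromo-2-methoxyphenol | COc1ccc(Br)cc1O | starting material
12 | 2-(benzyloxy)-4-bromo-1-methoxybenzene | COc1ccc(Br)cc1OCc1ccccc1 | intermediate
13 | [3-(benzyloxy)-4-methoxyphenyl]lithium (not isolated) | COc1ccc([Li])cc1OCc1ccccc1 | intermediate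
14 | [3-(benzyloxy)-4-methoxyphenyl]cerium dichloride (not isolated) | COc1ccc([Ce](Cl)Cl)cc1OCc1ccccc1 | intermediate
15 | (1R,2S,3S)-1-[3-(benzyloxy)-4-methoxyphenyl]-4,4,6,7-tetramethoxy-2,3-dimethyl-1,2,3,4-tetrahydronaphthalen-1-ol (not isolated; aryl trans to the adjacent methyl) | COc1ccc([C@@]2(O)c3cc(OC)c(OC)cc3C(OC)(OC)[C@@H](C)[C@@H]2C)cc1OCc1ccccc1 | intermediate
16 | (2S,3S,4R)-4-[3-(benzyloxy)-4-methoxyphenyl]-4-hydroxy-6,7-dimethoxy-2,3-dimethyl-3,4-dihydronaphthalen-1(2H)-one | COc1ccc([C@@]2(O)c3cc(OC)c(OC)cc3C(=O)[C@@H](C)[C@@H]2C)cc1OCc1ccccc1 | intermediate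
17 | (2S,3R,4R)-4-[3-(benzyloxy)-4-methoxyphenyl]-6,7-dimethoxy-2,3-dimethyl-3,4-dihydronaphthalen-1(2H)-one | COc1ccc([C@@H]2c3cc(OC)c(OC)cc3C(=O)[C@@H](C)[C@@H]2C)cc1OCc1ccccc1 | intermediate
18 | (2S,3R,4R)-4-(3-hydroxy-4-methoxyphenyl)-6,7-dimethoxy-2,3-dimethyl-3,4-dihydronaphthalen-1(2H)-one (2,3-trans, 3,4-cis) | COc1ccc([C@@H]2c3cc(OC)c(OC)cc3C(=O)[C@@H](C)[C@@H]2C)cc1O | target

Total step count: 8. Longest linear sequence: 7 (steps 1, 2, 3, 4, 6, 7, 8).

Steps most likely to fail

**Step 7.**
- Risk: proton loss from C3 of the C4 cation may outrun hydride transfer. Ring B then aromatises irreversibly and all three stereocentres are lost.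
- Risk: facial bias may also erode, because the pseudoaxial C2 methyl lies on the face that hydride has to reach.
- Fallback, which avoids a free cation: the route is left at 15, isolated by replacing the acid wash of step 6 with an aqueous NaHCO3 quench.
- Acetylation (Ac2O, DMAP, Et3N, CH2Cl2) should give the tertiary benzylic acetate F1.
- Hydrogenolysis over Pd/C (H2, EtOAc, trace Et3N) is expected to replace the acetate by hydrogen with inversion, the usual course on palladium. It should remove the benzyl group in the same operation, giving the ketal phenol F2.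
- Brief treatment with 0.5 M aq. HCl in THF at 0 °C frees the C1 ketone, and the route is rejoined at 18.

**Step 4.**
- Risk: the Lewis-acidic aluminium species may ionise the benzylic ketal of the enolate, which then loses methanol and aromatises.
- Risk: the aluminate may alkylate sluggishly, so that proton exchange gives unmethylated and doubly methylated material.
- Fallback, in two separate operations without aluminium: from 5, Me2Zn with Cu(OTf)2 and L in toluene at −25 °C, followed by a buffered aqueous quench, should give the β-methyl ketone F3.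
- The carbonyl of F3 has only one enolisable α-carbon, so LiN(SiMe3)2 in THF at −78 °C gives a single lithium enolate F4.
- Methylation of F4 with MeI anti to the β-methyl returns to the route at 10.

**Step 6.**
- Risk: the aryl metal may deprotonate the hindered, electron-rich ketone instead of adding.
- Risk: the doubly benzylic carbinol may dehydrate during the acid wash.

Further compounds
F1 | step 7 | (1R,2S,3S)-1-[3-(benzyloxy)-4-methoxyphenyl]-4,4,6,7-tetramethoxy-2,3-dimethyl-1,2,3,4-tetrahydronaphthalen-1-yl acetate | COc1ccc([C@@]2(OC(C)=O)c3cc(OC)c(OC)cc3C(OC)(OC)[C@@H](C)[C@@H]2C)cc1OCc1ccccc1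
F2 | step 7 | 2-methoxy-5-[(1R,2R,3S)-4,4,6,7-tetramethoxy-2,3-dimethyl-1,2,3,4-tetrahydronaphthalen-1-yl]phenol | COc1ccc([C@@H]2c3cc(OC)c(OC)cc3C(OC)(OC)[C@@H](C)[C@@H]2C)cc1O
F3 | step 4 | (S)-4,4,6,7-tetramethoxy-3-methyl-3,4-dihydronaphthalen-1(2H)-one | COc1cc2c(cc1OC)C(OC)(OC)[C@@H](C)CC2=O
F4 | step 4 | lithium (S)-4,4,6,7-tetramethoxy-3-methyl-3,4-dihydronaphthalen-1-olate | COc1cc2c(cc1OC)C(OC)(OC)[C@@H](C)C=C2O[Li]
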